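**Strategy**

The route rests on disconnecting the bond between the exocyclic CH2 on chroman C2 and C6, the β-carbon of the hydrindenone enone. Chroman O1 and that CH2 are both attached to C2, so they can be delivered together across a 1,1-disubstituted alkene: a palladium-catalysed asymmetric alkene carboetherification joins phenol 15, carrying a 3-methylbut-3-enyl chain, to β-bromo enone 11 and in one operation closes the pyran ring (O1–C2), sets the C2 stereocentre and forms the CH2–C6 bond. Bromo enone 11 derives from a cis-dimethylhydrindane-1,3-dione built by an auxiliary-controlled De Mayo sequence; a final Markovnikov hydration reveals the tertiary alcohol.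

Key step: step 8

Atom numbers used: chroman O1, C2; hydrindenone C3a, C4 (C=O), C5 (α-carbon), C6 (β-carbon), C7, C7a.

Assumption: in spiro dioxinone 4 the isopropyl-bearing carbon of the auxiliary shields one enone face, so the alkene adds to the other face in the cis-anti-cis sense; the menthone antipode that leads to the drawn cyclobutane configuration of 6 is chosen by trial.

**Route**

Step 1
Reactants: 1 menthone (enantiomer giving (3aS,7aS)-9); 2 2,2,6-trimethyl-4H-1,3-dioxin-4-one
Product: 4 2,10-dimethyl-7-(propan-2-yl)-1,5-dioxaspiro[5.5]undec-2-en-4-one (ester oxygen cis and 10-methyl trans to isopropyl), via acetylketene 3 (not isolated)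
Conditions: 1 (3 equiv), xylene, 140 °C, acetone distilled off; chromatographic separation of the two spiro epimers
Reagents that add atoms: none
Why: Thermolysis of 2 by a retro-hetero-Diels–Alder reaction releases acetone and acetylketene 3, which the carbonyl group of 1 traps in a hetero-Diels–Alder reaction (dioxinone exchange); the spiro centre forms unselectively, so the epimer with the ester oxygen cis to the isopropyl group is separated, and the neutral conditions avoid epimerisation of 1.

Step 2
Reactants: 4 spiro dioxinone; 5 1,2-dimethylcyclopentene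
Product: 6 cis-anti-cis cyclobutane photoadduct of 4 and 5
Conditions: 5 (5 equiv), hν (300 nm, Pyrex), acetone–MeCN, −40 °C; chromatography or crystallisation of the major diastereomer
Reagents that add atoms: none
Why: De Mayo-type [2+2] enone–alkene photocycloaddition through the dioxinone triplet: the four-membered ring can only be cis-fused to both rings, which places the two new methyl-bearing quaternary carbons cis, while their absolute configuration follows from addition to the enone face remote from the isopropyl-bearing carbon of the auxiliary in the less crowded cis-anti-cis sense, the major diastereomer being purified while the auxiliary is still attached.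

Step 3
Reactants: 6 photoadduct
Product: 9 (3aS,7aS)-3a,7a-dimethyloctahydro-1H-indene-4,6-dione, via cyclobutanol methyl ester 7 (not isolated), via keto ester 8 (not isolated)
Conditions: NaOMe (3 equiv), MeOH, 65 °C; then toluene, 110 °C (MeOH distilled off); aq. HCl; 9 separated from menthone by base extraction
Reagents that add atoms: none
Why: Second half of the De Mayo reaction followed by a Claisen (Dieckmann-type) condensation: methoxide opens the acylal and expels menthone, the strained cyclobutanolate of 7 fragments by retro-aldol cleavage to keto ester 8, and the methyl ketone enolate closes onto the ester to give the 1,3-dione as its stable enolate, with no bond to either quaternary stereocentre broken.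

Step 4
Reactants: 9 hydrindane-4,6-dione
Product: 10 (3aS,7aS)-6-hydroxy-3a,7a-dimethyl-5-(2-methylprop-2-en-1-yl)-1,2,3,3a,7,7a-hexahydro-4H-inden-4-one (enol form of the 5-(2-methylallyl)-4,6-dione)
Conditions: Pd(PPh3)4 (2 mol %), DBU (1.1 equiv), toluene, 50 °C
Reagents that add atoms: 2-methylallyl acetate, CC(=C)COC(C)=O
Why: Tsuji–Trost allylation: the soft enolate of the 1,3-dione attacks the symmetrical 2-methylallyl palladium complex at carbon C5 (O-allylation is reversible under the catalyst), and one equivalent of the acetate limits double allylation.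

Step 5
Reactants: 10 2-methylallyl dione (enol)
Product: 11 (3aS,7aS)-6-bromo-3a,7a-dimethyl-5-(2-methylprop-2-en-1-yl)-1,2,3,3a,7,7a-hexahydro-4H-inden-4-one
Conditions: Ph3PBr2 (1.2 equiv), Et3N (1.3 equiv), CH2Cl2, 0 °C to rt
Reagents that add atoms: dibromotriphenylphosphorane, BrP(Br)(c1ccccc1)(c1ccccc1)c1ccccc1
Why: Conversion of a 1,3-dione into a β-bromo enone by oxygen activation with the bromophosphonium reagent and addition–elimination of bromide: both the phosphonium transfer and the bromide attack favour the C6 oxygen and carbon, which lie next to a CH2 group, over C4 next to the quaternary C3a, and Et3N keeps HBr away from the 2-methylallyl alkene.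

Step 6
Reactants: 12 4-methoxy-2-methylphenol
Product: 13 2-(hydroxymethyl)-4-methoxy-6-methylphenol
Conditions: 37 % aq. HCHO (1.5 equiv), NaOH (1 equiv), H2O, N2, 20 °C; then aq. HCl to pH 6
Reagents that add atoms: formaldehyde, C=O
Why: Lederer–Manasse hydroxymethylation: the phenoxide attacks formaldehyde through its only free ortho position (the para position carries OMe), and a modest excess of formaldehyde at room temperature limits diarylmethane formation.

Step 7
Reactants: 13 2-(hydroxymethyl)-4-methoxy-6-methylphenol
Product: 15 4-methoxy-2-methyl-6-(3-methylbut-3-en-1-yl)phenol, via ortho-quinone methide 14 (not isolated)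
Conditions: CH2=C(CH3)CH2MgCl (3.5 equiv), THF–toluene, 0 to 80 °C; aq. NH4Cl
Reagents that add atoms: 2-methylallylmagnesium chloride, CC(=C)C[Mg]Cl
Why: Ortho-quinone methide formation and 1,4-addition: the bis(chloromagnesium) salt of 13 loses the benzylic oxygen on warming to give 14, which the excess Grignard reagent captures at the exocyclic methylene with rearomatisation; the 2-methylallyl nucleophile is symmetrical, so both of its ends give the same 3-methylbut-3-enyl chain.

Step 8
Reactants: 11 β-bromo enone; 15 4-methoxy-2-methyl-6-(3-methylbut-3-en-1-yl)phenol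
Product: 16 (3aS,7aS)-6-{[(2S)-6-methoxy-2,8-dimethyl-3,4-dihydro-2H-chromen-2-yl]methyl}-3a,7a-dimethyl-5-(2-methylprop-2-en-1-yl)-1,2,3,3a,7,7a-hexahydro-4H-inden-4-one
Conditions: Pd2(dba)3 (2.5 mol %), Siphos-PE (one antipode, 7.5 mol %), Cs2CO3 (2 equiv), toluene, 90 °C
Reagents that add atoms: none
Why: Alkene carboetherification under zerovalent palladium catalysis: oxidative addition into the C6–Br bond of 11 gives an alkenylpalladium bromide, Cs2CO3 exchanges bromide for the phenoxide of 15, the pendant 1,1-disubstituted alkene inserts syn into the Pd–O bond, and C(sp3)–C(sp2) reductive elimination from the resulting alkyl(alkenyl)palladium forms the CH2–C6 bond. The closest known reaction type is the palladium-catalysed synthesis of 2-substituted and 2,2-disubstituted chromans from 2-(but-3-enyl)phenols and aryl or alkenyl bromides. The pyran ring closes by 6-exo-trig syn-oxypalladation (O1–C2 bond), oxygen adding to the internal alkene carbon and palladium to the terminal CH2. The quaternary centre C2 is set in this insertion under control of the chiral ligand, whose antipode is chosen in a model run to deliver (2S); the stereocentres of 11 are remote, and any minor C2 epimer is a diastereomer of 16 that chromatography should remove. The step needs insertion to outrun C–O bond formation at C6 (reductive elimination or addition–elimination of the phenoxide), which the two ortho substituents of the phenoxide, the fully substituted bromo-enone carbon and the sparingly soluble carbonate base should secure; β-hydride elimination is excluded because C2, the carbon next to the palladium-bearing CH2, carries no hydrogen.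

Step 9
Reactants: 16 coupled 2-methylallyl enone
Product: 17 (3aS,7aS)-5-(2-hydroxy-2-methylpropyl)-6-{[(2S)-6-methoxy-2,8-dimethyl-3,4-dihydro-2H-chromen-2-yl]methyl}-3a,7a-dimethyl-1,2,3,3a,7,7a-hexahydro-4H-inden-4-one (CNP0224132.2)
Conditions: Co(acac)2 (20 mol %), PhSiH3 (2.5 equiv), O2 (1 atm), THF, 25 °C; then aq. Na2S2O3
Reagents that add atoms: dioxygen, O=O
Why: Mukaiyama hydration (cobalt-catalysed hydrogen atom transfer, trapping of the tertiary radical by O2 and reduction of the peroxide): the 1,1-disubstituted alkene reacts far faster than the tetrasubstituted, electron-poor enone double bond and gives the Markovnikov tertiary alcohol, which is not a stereocentre.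

**Compound list**

1 | menthone, trans-5-methyl-2-(propan-2-yl)cyclohexan-1-one (one enantiomer; auxiliary stereochemistry not shown in 1, 4 and 6) | CC1CCC(C(=O)C1)C(C)C | starting material
2 | 2,2,6-trimethyl-4H-1,3-dioxin-4-one | CC1=CC(=O)OC(C)(C)O1 | starting material
3 | acetylketene (3-oxobut-1-en-1-one) | CC(=O)C=C=O | intermediate
4 | 2,10-dimethyl-7-(propan-2-yl)-1,5-dioxaspiro[5.5]undec-2-en-4-one (spiro dioxinone of menthone, epimer with the ester oxygen cis to isopropyl) | CC1=CC(=O)OC2(O1)CC(C)CCC2C(C)C | intermediate
5 | 1,2-dimethylcyclopentene | CC1=C(C)CCC1 | starting material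
6 | photoadduct: cyclobutane fused to the spiro-menthane dioxanone and to the cyclopentane, the two rings on opposite faces of the cyclobutane (cis-anti-cis), three methyl groups on the cyclobutane carbons, cyclobutane configuration as in the SMILES | O=C1[C@@H]2[C@](C)(OC3(O1)CC(C)CCC3C(C)C)[C@@]4(C)CCC[C@@]24C | intermediate
7 | methyl (1S,5S,6S,7S)-7-hydroxy-1,5,7-trimethylbicyclo[3.2.0]heptane-6-carboxylate | COC(=O)[C@@H]1[C@](C)(O)[C@@]2(C)CCC[C@@]12C | intermediate
8 | methyl 2-[(1S,2S)-2-acetyl-1,2-dimethylcyclopentyl]acetate | CC(=O)[C@@]1(C)CCC[C@@]1(C)CC(=O)OC | intermediate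
9 | (3aS,7aS)-3a,7a-dimethyloctahydro-1H-indene-4,6-dione (cis-fused, both methyl groups cis) | O=C1CC(=O)[C@@]2(C)CCC[C@@]2(C)C1 | intermediate
10 | (3aS,7aS)-6-hydroxy-3a,7a-dimethyl-5-(2-methylprop-2-en-1-yl)-1,2,3,3a,7,7a-hexahydro-4H-inden-4-one (enol tautomer) | OC1=C(CC(C)=C)C(=O)[C@@]2(C)CCC[C@@]2(C)C1 | intermediate
11 | (3aS,7aS)-6-bromo-3a,7a-dimethyl-5-(2-methylprop-2-en-1-yl)-1,2,3,3a,7,7a-hexahydro-4H-inden-4-one | BrC1=C(CC(C)=C)C(=O)[C@@]2(C)CCC[C@@]2(C)C1 | intermediate
12 | 4-methoxy-2-methylphenol | COc1ccc(O)c(C)c1 | starting material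
13 | 2-(hydroxymethyl)-4-methoxy-6-methylphenol | COc1cc(C)c(O)c(CO)c1 | intermediate
14 | 4-methoxy-2-methyl-6-methylidenecyclohexa-2,4-dien-1-one (ortho-quinone methide) | C=C1C=C(OC)C=C(C)C1=O | intermediate
15 | 4-methoxy-2-methyl-6-(3-methylbut-3-en-1-yl)phenol | COc1cc(C)c(O)c(CCC(C)=C)c1 | intermediate
16 | (3aS,7aS)-6-{[(2S)-6-methoxy-2,8-dimethyl-3,4-dihydro-2H-chromen-2-yl]methyl}-3a,7a-dimethyl-5-(2-methylprop-2-en-1-yl)-1,2,3,3a,7,7a-hexahydro-4H-inden-4-one | COc1cc(C)c2c(c1)CC[C@@](C)(CC1=C(CC(C)=C)C(=O)[C@@]3(C)CCC[C@@]3(C)C1)O2 | intermediate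
17 | (3aS,7aS)-5-(2-hydroxy-2-methylpropyl)-6-{[(2S)-6-methoxy-2,8-dimethyl-3,4-dihydro-2H-chromen-2-yl]methyl}-3a,7a-dimethyl-1,2,3,3a,7,7a-hexahydro-4H-inden-4-one | COc1cc(C)c2c(c1)CC[C@@](C)(CC1=C(CC(C)(C)O)C(=O)[C@@]3(C)CCC[C@@]3(C)C1)O2 | target

**Step count and risks**

Total step count: 9. Longest linear sequence: 7 (steps 1, 2, 3, 4, 5, 8, 9).

Steps most likely to fail:

1. Step 8. The phenoxide may bond to C6 without alkene insertion (C–O reductive elimination or addition–elimination), and facial discrimination in the oxypalladation may be insufficient, so that both C2 epimers form. The fallback uses known chemistry, sets out from 15 and returns at 16. Enantioselective domino Wacker cyclisation/methoxycarbonylation of 15 (Pd(OCOCF3)2, a Bn-BOXAX bis(oxazoline) ligand, p-benzoquinone, CO, MeOH) should give methyl 2-[(2S)-6-methoxy-2,8-dimethylchroman-2-yl]acetate F1 with the C2 centre already in place. Saponification (LiOH, aq. THF) to the chromanylacetic acid F2 and coupling with N-hydroxyphthalimide (DIC, DMAP) should give the redox-active ester F3. Its decarboxylative alkenylation with 11 (NiBr2(dme), 4,4'-di-tert-butyl-2,2'-bipyridine, Zn, DMA) forms the same CH2–C6 bond through the primary chromanylmethyl radical and gives 16.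

2. Step 2. Facial selectivity or the cis-anti-cis preference may be poor, and either erodes the enantiomeric purity of 9 unless the diastereomers are separated; hydrogen abstraction from the tetrasubstituted alkene may also compete with cycloaddition. The fallback gives up auxiliary control for a resolution, sets out from 2 and 5 and returns at 8. Irradiation of 2 with 5 should give the racemic photoadduct F4, and KOH in aqueous MeOH (hydrolysis, loss of acetone, retro-aldol cleavage) the racemic keto acid F5. Crystallisation with the 1-phenylethylamine antipode whose salt with the (1S,2S)-acid is the less soluble one gives the salt F6. Acidification gives the (1S,2S)-keto acid F7, and esterification (MeOH, cat. H2SO4) gives keto ester 8, which enters the Claisen condensation of step 3.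

3. Step 7. The chloromagnesium alkoxide is a poor leaving group, so quinone methide formation may stall, or the quinone methide may oligomerise faster than the Grignard reagent traps it. The fallback builds the chain by carbonyl chemistry, sets out from 12 and returns at 15. Magnesium-mediated ortho-formylation (MgCl2, Et3N, paraformaldehyde, MeCN, reflux) should give 2-hydroxy-5-methoxy-3-methylbenzaldehyde F8. Claisen–Schmidt condensation with acetone (aq. NaOH) gives the (E)-enone F9, hydrogenation (H2, Pd/C, EtOAc) the saturated ketone F10, and Wittig methylenation (Ph3PCH3Br, KOtBu, 2.5 equiv, THF) gives 15.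

**Further compounds**

F1 | step 8 | methyl 2-[(2S)-6-methoxy-2,8-dimethyl-3,4-dihydro-2H-chromen-2-yl]acetate | COc1cc(C)c2c(c1)CC[C@@](C)(CC(=O)OC)O2
F2 | step 8 | 2-[(2S)-6-methoxy-2,8-dimethyl-3,4-dihydro-2H-chromen-2-yl]acetic acid | COc1cc(C)c2c(c1)CC[C@@](C)(CC(=O)O)O2
F3 | step 8 | 1,3-dioxoisoindolin-2-yl 2-[(2S)-6-methoxy-2,8-dimethyl-3,4-dihydro-2H-chromen-2-yl]acetate | COc1cc(C)c2c(c1)CC[C@@](C)(CC(=O)ON1C(=O)c3ccccc3C1=O)O2
F4 | step 2 | racemic photoadduct of 2 and 5 (both enantiomers) | O=C1[C@@H]2[C@](C)(OC(C)(C)O1)[C@@]3(C)CCC[C@@]23C.O=C1[C@H]2[C@@](C)(OC(C)(C)O1)[C@]3(C)CCC[C@]23C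
F5 | step 2 | racemic cis-2-(2-acetyl-1,2-dimethylcyclopentyl)acetic acid (both enantiomers) | CC(=O)[C@@]1(C)CCC[C@@]1(C)CC(=O)O.CC(=O)[C@]1(C)CCC[C@]1(C)CC(=O)O
F6 | step 2 | 1-phenylethylammonium 2-[(1S,2S)-2-acetyl-1,2-dimethylcyclopentyl]acetate (amine stereochemistry not shown) | CC(=O)[C@@]1(C)CCC[C@@]1(C)CC(=O)[O-].CC([NH3+])c1ccccc1
F7 | step 2 | 2-[(1S,2S)-2-acetyl-1,2-dimethylcyclopentyl]acetic acid | CC(=O)[C@@]1(C)CCC[C@@]1(C)CC(=O)O
F8 | step 7 | 2-hydroxy-5-methoxy-3-methylbenzaldehyde | COc1cc(C)c(O)c(C=O)c1
F9 | step 7 | (E)-4-(2-hydroxy-5-methoxy-3-methylphenyl)but-3-en-2-one | COc1cc(C)c(O)c(/C=C/C(C)=O)c1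
F10 | step 7 | 4-(2-hydroxy-5-methoxy-3-methylphenyl)butan-2-one | COc1cc(C)c(O)c(CCC(C)=O)c1
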